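| flask | left-handed substrate | right-handed substrate | reagent | free catalyst | remark |
|---|---|---|---|---|---|
| Thursday's | 1.2 M | 1.2 M | 0.96 M | 24 mM | the very flask that is asked about, followed so far |
| Wednesday's | 1.8 M | 1.8 M | 0.96 M | 24 mM | run made earlier |
| flask | 1.2 M | 1.2 M | 0.960 M | 24 mM |  |

- Thursday's (time / min: left-handed product / %): 0.417: 0.7; 1.00: 1.6; 2.00: 1.7; 3.00: 3.3; 4.00: 3.9; 6.00: 5.0; 8.00: 6.5
- Wednesday's (time / min: left-handed product / %): 3.00: 2.8; 5.00: 4.4; 8.00: 6.4; 12.0: 8.1; 20.0: 10.3; 30.0: 12.5; 40.0: 13.6

(each reading ± 0.3 percentage points)

- apparent order in free catalyst when 10% of the left-handed substrate and right-handed substrate together are converted (percent change of the rate of making left-handed product for one percent more free catalyst charged)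

If the free catalyst lasted, one percent more of it would mean one percent more rate. Suppose instead that it dies at a steady fractional rate. A larger charge then reaches the conversion sooner, with less of itself dead, so the order rises above 1.

We read that decay from Wednesday's run, taking the rate as proportional to c(free catalyst)·c(left-handed substrate)·c(reagent). The rate falls from 0.0336 M min⁻¹ over the first 3.00 min to 0.00396 M min⁻¹ between 30.0 min and 40.0 min. No run measures the right-handed product, so we suppose that it forms at 0.5 times the rate of the left-handed product and that each product uses one reagent. With 0.470 M of left-handed product made, 0.705 M of reagent is then used, and the two other concentrations account for a factor of 5.09. So 60.0% of the activity survives, which gives a decay constant of 0.0153 min⁻¹.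

Thursday's flask shows 6.5% left-handed product at 8.00 min, and with the right-handed product as supposed that makes 9.75% converted, close to the 10% we look at. Our loss number is 0.122: the decay constant times the time to reach the conversion looked at. The order is 1 plus this number, so we reckon 1.12.

Is one number enough? Wednesday's stretch from 12.0 min to 20.0 min, read the same way, gives 0.0200 min⁻¹, which is 1.31 times the first reading, so one constant serves for a rough figure and no more.

The forecast gives 1.15, range 0.9 to 1.5: “No run varied the catalyst, so I guess slightly above 1.”

The flask gives 1.2.

    reagent + free catalyst + left-handed substrate → free catalyst + left-handed product (k = 0.0160 M⁻² s⁻¹)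
    reagent + free catalyst + right-handed substrate → free catalyst + right-handed product (k = 0.00720 M⁻² s⁻¹)
    2 free catalyst → spent catalyst A (k = 0.00120 M⁻¹ s⁻¹)
    free catalyst → spent catalyst B (k = 3.40 × 10⁻⁴ s⁻¹)

Removing the formation of spent catalyst B from Thursday's flask lowers the order from 1.2 to 1.0, so this step is a part of the reason for the excess. On the apparent order in reagent the same removal has the largest single effect, from 1.6 to 1.4. Its constant 1.2 h⁻¹ times the 8.43 min to the conversion gives a loss number of 0.172, above our 0.122. Carried to 1.00 h, the same product leaves 29.4% of the free catalyst, and Thursday's flask holds 26.3%.

(The readings come from a simulation for substances that don't exist; noise was put on by code.)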